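- The constants 0.15 h⁻¹ and 1.4 M⁻¹ h⁻¹ belong to steps of different order, so I first looked for the one concentration that would put the coupling step on the same footing as the step from substrate to intermediate.

    substrate + target → side product (k1 = 8.5 M⁻¹ h⁻¹)
    substrate → intermediate (k2 = 0.15 h⁻¹)
    coupling partner + intermediate → target (k3 = 1.4 M⁻¹ h⁻¹)

the same everywhere: substrate 20 mM (in portions, 3); time 20 h

| charge | coupling partner | remark |
|---|---|---|
| alder | 1.20 equiv | the portions of substrate follow each other after 6.0 h, the first at the start |
| maple | 3.00 equiv | the portions of substrate follow each other after 6.0 h, the first at the start |
| cedar | 7.50 equiv | the portions of substrate follow each other after 6.0 h, the first at the start |

* which of these there is most of at the end, counted by the substrate in it, alder (intermediate / substrate / side product / target)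
* which of these there is most of at the end, counted by the substrate in it, maple (intermediate / substrate / side product / target)
* which of these there is most of at the end, counted by the substrate in it, cedar (intermediate / substrate / side product / target)
* amount of the one of these that there is most of at the end, in percent of the substrate charged, alder
* amount of the one of these that there is most of at the end, in percent of the substrate charged, maple
* amount of the one of these that there is most of at the end, in percent of the substrate charged, cedar

- in percentages every species weighs as the substrate in it: one side product counts as two
- run time (alder): 20 h

- Alder, maple and cedar differ in the equivalents of coupling partner. In maple the whole substrate charge can take at most 33.3% of the coupling partner, so c(coupling partner) stays near 60.0 mM and the coupling step is pseudo-first-order in intermediate.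
- For maple, the natural logarithm of two over the coupling constant times c(coupling partner) gives 8.25 h. I carried this time as the hand-over half-life, the half-life of intermediate as it passes to target at a steady c(coupling partner). It is 21 h for alder and 3.30 h for cedar.
- By the end of the run the portions have stood for 14.0 h on average, and substrate lasts 6.67 h on average before it turns to intermediate, so I gave an intermediate a window of about 7.33 h.
- Maple's hand-over half-life is longer than the window and cedar's is shorter. I therefore expected intermediate to lead in maple and target in cedar. Alder's is longer still, so I expected intermediate to lead there too.
- My reckoning stopped at the leaders and gave no percentages. In alder, target reacting with substrate has a half-life of 4.1 h at the whole charge, shorter than the run, and I did not follow that loss by hand.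
- The forecast named the same leaders and went on to amounts: intermediate at 60% in alder, intermediate at 39% in maple and target at 44% in cedar. Its grounds were these: “I stepped each run through its portions by hand, in 2–3 h steps, using mM units.”
- The simulation gave intermediate at 60.7% in alder, intermediate at 38.6% in maple and target at 44.4% in cedar.
- Intermediate and target stand equal at 3.61 equiv of coupling partner, all else as stated. There the hand-over half-life is 6.86 h, shorter than maple's 8.25 h and a little under my window of 7.33 h. The neighbouring flask is alder with 4.80 equiv of coupling partner, its other charges and time unchanged. Its c(coupling partner) is 96.0 mM and its hand-over half-life is 5.16 h, shorter than that. The neighbouring flask ended with 38.3% of target, more than its 25.8% of intermediate.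

The constants used here were set for the occasion, and the outcome is calculated.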